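**Assumption:** the [C@@H] centre in the target SMILES is (S) by CIP analysis, and the route is built to deliver (S). 4-Hydroxyphenylpyruvic acid and 2,4,6-tribromoresorcinol are taken as commercial.

## Retrosynthetic overview

1. Target ⇐ one mild-acid global deprotection of a tris-MOM / O-TES protected α-silyloxy ketone.
2. Aryl–C(=O) bond ⇐ aryllithium (from a diprenylated aryl bromide) plus an (S)-α-silyloxy Weinreb amide.
3. Weinreb amide ⇐ (S)-4-hydroxyphenyllactic acid ⇐ L-lactate dehydrogenase reduction of achiral 4-hydroxyphenylpyruvic acid, which sets the only stereocentre.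
4. Aryl bromide ⇐ 2,4,6-tribromoresorcinol bis-MOM ether by two successive Br/Li exchange–prenylations (central Br first, then one of two symmetry-equivalent Br).
5. No rings are formed; both benzene rings come intact from the starting materials.

Compounds are numbered in order of appearance in the forward steps.

## Fragment A: chiral Weinreb amide

**Step 1**
Reactants: 1, 4-hydroxyphenylpyruvic acid
Product: 2, (S)-2-hydroxy-3-(4-hydroxyphenyl)propanoic acid
Conditions: L-lactate dehydrogenase (NADH-dependent L-2-hydroxy-acid dehydrogenase, a ketoreductase-class enzyme), NAD+ (cat.), formate dehydrogenase, HCO2Na, KPi buffer pH 7.0, 30 °C; then HCl to pH 2, EtOAc extraction, recrystallise; check ee by chiral HPLC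
Reagents that add atoms: none (only H, delivered from formate via NADH)
Why: Enzymatic asymmetric carbonyl reduction; the dehydrogenase delivers hydride to the re face of the 2-oxo acid to give the (S)-hydroxy acid, and CO2 loss from formate makes it irreversible.

**Step 2**
Reactants: 2, (S)-2-hydroxy-3-(4-hydroxyphenyl)propanoic acid; 3, methanol
Product: 4, methyl (S)-2-hydroxy-3-(4-hydroxyphenyl)propanoate
Conditions: MeOH, AcCl (0.3 equiv, HCl in situ), 0 °C → rt
Reagents that add atoms: methanol, CO
Why: Fischer esterification; the stereocentre is not involved and α-hydroxy acids do not racemise under these conditions.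

**Step 3**
Reactants: 4, methyl (S)-2-hydroxy-3-(4-hydroxyphenyl)propanoate; 5, chloromethyl methyl ether (MOMCl)
Product: 6, methyl (S)-2-hydroxy-3-[4-(methoxymethoxy)phenyl]propanoate
Conditions: MOMCl (1.1 equiv), K2CO3, acetone, 0 °C → rt
Reagents that add atoms: MOMCl, COCCl
Why: Williamson-type O-alkylation; only the phenol (pKa ~10) is deprotonated by K2CO3, so the secondary alcohol stays free.

**Step 4**
Reactants: 6, methyl (S)-2-hydroxy-3-[4-(methoxymethoxy)phenyl]propanoate; 7, chlorotriethylsilane (TESCl)
Product: 8, methyl (S)-3-[4-(methoxymethoxy)phenyl]-2-(triethylsilyloxy)propanoate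
Conditions: TESCl (1.3 equiv), imidazole, CH2Cl2, 0 °C → rt
Reagents that add atoms: TESCl, CC[Si](Cl)(CC)CC
Why: Standard silylation of a secondary alcohol; TES is chosen because it later cleaves under the same mild acid as the aryl MOM ethers.

**Step 5**
Reactants: 8, methyl (S)-3-[4-(methoxymethoxy)phenyl]-2-(triethylsilyloxy)propanoate; 9, N,O-dimethylhydroxylamine hydrochloride
Product: 10, (S)-N-methoxy-3-[4-(methoxymethoxy)phenyl]-N-methyl-2-(triethylsilyloxy)propanamide
Conditions: MeNH(OMe)·HCl (1.6 equiv), i-PrMgCl (3.2 equiv), THF, −20 → 0 °C; aq. NH4Cl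
Reagents that add atoms: N,O-dimethylhydroxylamine hydrochloride, CNOC.Cl
Why: Direct ester aminolysis by the magnesium amide (Weinreb amide formation); α-silyloxy esters undergo this at ≤0 °C without epimerisation.

## Fragment B: diprenylated aryl bromide

**Step 6**
Reactants: 11, 2,4,6-tribromoresorcinol; 5, MOMCl
Product: 12, 1,3,5-tribromo-2,4-bis(methoxymethoxy)benzene
Conditions: NaH (2.5 equiv), MOMCl (2.5 equiv), DMF, 0 °C → rt
Reagents that add atoms: MOMCl, COCCl
Why: O-alkylation of the two acidic bromophenols; MOM ethers tolerate organolithiums and stabilise adjacent aryllithiums.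

**Step 7**
Reactants: 12, 1,3,5-tribromo-2,4-bis(methoxymethoxy)benzene; 13, prenyl bromide (1-bromo-3-methylbut-2-ene)
Product: 14, 1,5-dibromo-2,4-bis(methoxymethoxy)-3-(3-methylbut-2-en-1-yl)benzene
Conditions: n-BuLi (1.05 equiv), THF, −78 °C, 20 min; CuBr·SMe2 (1.1 equiv), −78 → −40 °C; prenyl bromide (1.5 equiv), −78 °C → rt
Reagents that add atoms: prenyl bromide, CC(C)=CCBr
Why: Br/Li exchange is expected at the bromine flanked by two OMOM groups (the most stabilised, doubly chelated aryllithium), and the arylcopper then couples with prenyl bromide in SN2 fashion, since γ-attack would build a quaternary carbon. The C2-symmetric product is easy to confirm by NMR.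

**Step 8**
Reactants: 14, 1,5-dibromo-2,4-bis(methoxymethoxy)-3-(3-methylbut-2-en-1-yl)benzene; 13, prenyl bromide
Product: 15, 1-bromo-2,4-bis(methoxymethoxy)-3,5-bis(3-methylbut-2-en-1-yl)benzene
Conditions: n-BuLi (1.0 equiv), THF, −78 °C, 20 min; CuBr·SMe2 (1.1 equiv); prenyl bromide (1.5 equiv), −78 °C → rt
Reagents that add atoms: prenyl bromide, CC(C)=CCBr
Why: The two remaining bromines are equivalent by symmetry, so mono Br/Li exchange and copper-mediated allylation give a single regioisomer; exchange at −78 °C is much faster than benzylic/allylic deprotonation of the existing prenyl group.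

## Coupling and endgame

**Step 9**
Reactants: 15, 1-bromo-2,4-bis(methoxymethoxy)-3,5-bis(3-methylbut-2-en-1-yl)benzene (1.3 equiv); 10, (S)-N-methoxy-3-[4-(methoxymethoxy)phenyl]-N-methyl-2-(triethylsilyloxy)propanamide (1.0 equiv)
Product: 16, (S)-1-[2,4-bis(methoxymethoxy)-3,5-bis(3-methylbut-2-en-1-yl)phenyl]-3-[4-(methoxymethoxy)phenyl]-2-(triethylsilyloxy)propan-1-one
Conditions: 15, n-BuLi (1.25 equiv), THF, −78 °C, 20 min; then 10 in THF, −78 → −20 °C; sat. aq. NH4Cl at −20 °C
Reagents that add atoms: none (both partners are the listed reactants)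
Why: Weinreb ketone synthesis; the chelated tetrahedral intermediate prevents over-addition and releases the ketone only on quench, so the α-silyloxy stereocentre is never enolised.

**Step 10**
Reactants: 16, the protected ketone
Product: 17, Lespeflorin C6, (S)-1-[2,4-dihydroxy-3,5-bis(3-methylbut-2-en-1-yl)phenyl]-2-hydroxy-3-(4-hydroxyphenyl)propan-1-one
Conditions: 3 M aq. HCl/MeOH (1:4), degassed, rt → 40 °C, monitored by LC-MS; NaHCO3 quench, EtOAc extraction
Reagents that add atoms: none
Why: Acid-catalysed acetal hydrolysis of the three aryl MOM ethers with concurrent TES solvolysis. These conditions are mild enough that prenyl-to-chroman cyclisation and ketol enolisation should be slow, so the stereocentre is retained.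

## Compound list

1 | 4-hydroxyphenylpyruvic acid | O=C(O)C(=O)Cc1ccc(O)cc1 | starting material
2 | (S)-2-hydroxy-3-(4-hydroxyphenyl)propanoic acid | O=C(O)[C@@H](O)Cc1ccc(O)cc1 | intermediate
3 | methanol | CO | starting material
4 | methyl (S)-2-hydroxy-3-(4-hydroxyphenyl)propanoate | COC(=O)[C@@H](O)Cc1ccc(O)cc1 | intermediate
5 | chloromethyl methyl ether (MOMCl) | COCCl | starting material
6 | methyl (S)-2-hydroxy-3-[4-(methoxymethoxy)phenyl]propanoate | COC(=O)[C@@H](O)Cc1ccc(OCOC)cc1 | intermediate
7 | chlorotriethylsilane | CC[Si](Cl)(CC)CC | starting material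
8 | methyl (S)-3-[4-(methoxymethoxy)phenyl]-2-(triethylsilyloxy)propanoate | COC(=O)[C@@H](O[Si](CC)(CC)CC)Cc1ccc(OCOC)cc1 | intermediate
9 | N,O-dimethylhydroxylamine hydrochloride | CNOC.Cl | starting material
10 | (S)-N-methoxy-3-[4-(methoxymethoxy)phenyl]-N-methyl-2-(triethylsilyloxy)propanamide | CON(C)C(=O)[C@@H](O[Si](CC)(CC)CC)Cc1ccc(OCOC)cc1 | intermediate
11 | 2,4,6-tribromoresorcinol | Oc1c(Br)cc(Br)c(O)c1Br | starting material
12 | 1,3,5-tribromo-2,4-bis(methoxymethoxy)benzene | COCOc1c(Br)cc(Br)c(OCOC)c1Br | intermediate
13 | prenyl bromide (1-bromo-3-methylbut-2-ene) | CC(C)=CCBr | starting material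
14 | 1,5-dibromo-2,4-bis(methoxymethoxy)-3-(3-methylbut-2-en-1-yl)benzene | COCOc1c(Br)cc(Br)c(OCOC)c1CC=C(C)C | intermediate
15 | 1-bromo-2,4-bis(methoxymethoxy)-3,5-bis(3-methylbut-2-en-1-yl)benzene | COCOc1c(Br)cc(CC=C(C)C)c(OCOC)c1CC=C(C)C | intermediate
16 | (S)-1-[2,4-bis(methoxymethoxy)-3,5-bis(3-methylbut-2-en-1-yl)phenyl]-3-[4-(methoxymethoxy)phenyl]-2-(triethylsilyloxy)propan-1-one | COCOc1c(C(=O)[C@@H](O[Si](CC)(CC)CC)Cc2ccc(OCOC)cc2)cc(CC=C(C)C)c(OCOC)c1CC=C(C)C | intermediate
17 | Lespeflorin C6, (S)-1-[2,4-dihydroxy-3,5-bis(3-methylbut-2-en-1-yl)phenyl]-2-hydroxy-3-(4-hydroxyphenyl)propan-1-one | CC(C)=CCc1cc(C(=O)[C@@H](O)Cc2ccc(O)cc2)c(O)c(CC=C(C)C)c1O | target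

## Summary

**Total steps:** 10.
**Longest linear sequence:** 7 steps (Steps 1, 2, 3, 4, 5, 9, 10). The aryl branch is 3 steps before the convergent coupling.

**Three steps most likely to fail, with fallbacks:**

1. **Step 7 (regioselective first Br/Li exchange and SN2 prenylation).** Exchange at the wrong bromine or γ-attack would give isomers. Fallback: drop the halogen handles and build the ring by successive directed ortho-metalations of 1,3-bis(methoxymethoxy)benzene: lithiate C2 and prenylate, lithiate C4 and prenylate, then lithiate C6 and add directly to Weinreb amide 10.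

2. **Step 9 (aryllithium addition to the Weinreb amide).** The ortho-substituted aryllithium may act as a base, causing N–O fragmentation or α-deprotonation and low conversion. Fallback: reduce 10 to the α-silyloxy aldehyde (DIBAL-H, −78 °C), add the aryllithium to the aldehyde, and oxidise the resulting carbinol mixture to ketone 16 with Dess–Martin periodinane.

3. **Step 10 (global acidic deprotection).** The o-prenylphenols may cyclise to chromans, or the ketol may partly isomerise or racemise before the last MOM group is removed. Fallback: redesign the protection so the endgame is non-acidic. Use allyl ethers on all three phenols (allyl bromide in Steps 3 and 6), remove them with Pd(PPh3)4/morpholine, then remove the TES group with HF·pyridine.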